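If product speeds its own making, we can try one self-feeding curve with one time constant on these runs, and that constant is what we want from them.

| setting | north | north-east | west | south-west | south |
|---|---|---|---|---|---|
| starting material | 250 mM | 150 mM | 250 mM | 250 mM | 250 mM |
| partner | 625 mM | 525 mM | 1200 mM | 625 mM | 4100 mM |
| free catalyst | 0.500 mM | 0.500 mM | 0.500 mM | 0.250 mM | 0.500 mM |
| time |  |  |  |  | 4.2 min |

| run | time / min | [product] / mM |
|---|---|---|
| north run | 0.53 | 11.7 |
| north run | 1.1 | 26.9 |
| north run | 1.6 | 42.3 |
| north run | 2.1 | 60.6 |
| north run | 2.6 | 79.5 |
| north run | 3.1 | 101.7 |
| north run | 3.7 | 126.1 |
| north run | 4.2 | 145.1 |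
| north-east run | 0.53 | 6.4 |
| north-east run | 1.1 | 13.5 |
| north-east run | 1.6 | 21.1 |
| north-east run | 2.1 | 28.2 |
| north-east run | 2.6 | 37.3 |
| north-east run | 3.1 | 43.6 |
| north-east run | 3.7 | 55.5 |
| north-east run | 4.2 | 62.9 |
| west run | 0.53 | 13.5 |
| west run | 1.1 | 34.7 |
| west run | 1.6 | 56.4 |
| west run | 2.1 | 84.1 |
| west run | 2.6 | 110.2 |
| west run | 3.1 | 134.3 |
| west run | 3.7 | 163.8 |
| west run | 4.2 | 185.8 |
| south-west run | 0.53 | 5.3 |
| south-west run | 1.1 | 9.6 |
| south-west run | 1.6 | 18.8 |
| south-west run | 2.1 | 27.6 |
| south-west run | 2.6 | 40.1 |
| south-west run | 3.1 | 55.4 |
| south-west run | 3.7 | 71.0 |
| south-west run | 4.2 | 86.7 |

(scatter of a reading: 1 mM)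

- Overall: starting material + partner -> product, with free catalyst as catalyst.
- Constant volume, constant temperature.
- The analysis sees a species whether free or bound.
- "The second partner" is partner.
- An order is taken over about fifteen percent of the charge, up and down.

1. apparent order in [partner] of the starting rate, round the charge of the north run (the rate where two percent of its starting material have turned into product)
2. apparent order in [starting material] of the starting rate, round the charge of the north run (the rate where two percent of its starting material have turned into product) (one fixed amount of product, the same in the runs compared)
3. the north-east run starts with 100 mM less of starting material and of partner than the north run, and with no product. Compared where both hold the same amount of starting material, once fifteen percent of what the north-east run was charged with has turned into product, is the north-east run faster, slower or alike (within a tenth)?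
4. product in the south run at 4.2 min, as a share of the starting material charged

Let P be product, A the starting material charged, and p a seed: the amount of product that pushes as hard as the catalyst does. We take the rate as (P+p)(A−P)/(τ(A+p)), which is autocatalysis on a catalysed start, and it integrates in closed form to t/τ = ln[A(P+p)/(p(A−P))]. In the north run, the rate per unit of remaining starting material climbs from 0.128 min⁻¹ near 26.9 mM of product to 0.286 min⁻¹ near 101.7 mM, and the straight line through these two readings gives p = 34.0 mM.

The last readings then give τ = 1.66 min for the north run and 1.30 min for the west run. An earlier west reading gives 1.28 min, so the seed read in the north run serves the west run too. We assume τ = τ∞ + c/R, with R the partner charged. These two runs then give τ∞ = 0.913 min, the floor of the time constant, the part of τ that does not fall with partner at a fixed charge of starting material and free catalyst. The part that does fall, as a share of τ, is the order in partner: 0.450 at the north charge.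

What must we know well for the south run? Its τ is 1.03 min, and the partner charge enters through c/R, just 0.117 min of that. A seed larger by half, at the same τ, gives a share of 90.9%. A floor larger by half gives 65.7%. So of the two, the floor is the number to hold firmly. With the values as read, solving the curve for P, we commit to 87.6% of the charge in the south run.

The forecast gave 0.22, 1, slower and 97%, holding that “the south run should be essentially complete unless the partner effect saturates strongly”, and its share is higher than ours. The simulation gives 0.46, 0.91, slower and 85.0%.

    2 free catalyst ⇌ catalyst dimer, settled at all times (7070 M⁻¹)
    catalyst dimer + starting material + partner → product + catalyst dimer (2424 M⁻² min⁻¹)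
    starting material + partner + product → 2 product (11.76 M⁻² min⁻¹)
    starting material + partner ⇌ idle substrate-reagent adduct, settled at all times (3.410 M⁻¹)

The south run stands 2.6 percentage points below our share, with the floor carried over unchanged. On the north-east run, which played no part in reading the floor, the same τ∞, scaled by A+p for the smaller charge, gives τ = 2.78 min. A quarter of that charge should then be product at 2.87 min, and the north-east run reached it at 2.66 min. The floor goes with the idle substrate-reagent adduct: in the north run, the joining of starting material and partner to that adduct brings the order in partner to 0.46, from the 1.0 it has without that joining.

(The earlier runs and the new flask are simulated for substances that don't exist; the scatter is artificial.)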